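**Plan**
- Retrosynthesis: the acetonide and the O6–C12 lactone bond (from a C6/C12 diol) are cut first, then C2–C3 of the furanone, which returns a nine-membered lactone. That lactone is opened at its C3–O10 ester bond, and the chain is cut at C5–C6 (thioester plus alkylzinc) and C7–C8 (aldol).
- Enabling feature: the 3(2H)-furanone (ring O, C3, C2, C1, C10) is the condensation product of an ester joining the C10 oxygen to C3 and an acetyl group (C1, C2) on C10. The bridging oxygen and C3–C10 can therefore first exist as a nine-membered lactone.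
- Forward order: chain assembly (C7–C8, then C5–C6, then reduction at C6 with transfer of the side-chain ester to O8), nine-membered lactone, then furanone and ten-membered carbocycle in one operation, α-methylene-γ-butyrolactone last.
- Stereochemistry: C10 from (S)-citramalic acid, C4 from (R)-3-bromo-2-methylpropan-1-ol, C2' from (R)-3-bromo-2-hydroxy-2-methylpropanoic acid, C7 and C8 from an (R)-benzyloxazolidinone syn-aldol, C6 from 1,3-anti reduction directed by O8.

Key step: step 22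

Remark: atoms carry germacrane numbers (C1 ketone, C3 furanone carbon on oxygen, C6 lactone carbinol, C8 ester carbinol, C10 quaternary, C12 lactone carbonyl, C2' side-chain carbinol); compounds 1, 8, 13, 18 and 25 are taken to be catalogue chemicals.

**Route**

Step 1
Reactants: 1 (S)-citramalic acid
Product: 2 2-[(4S)-2,2,4-trimethyl-5-oxo-1,3-dioxolan-4-yl]acetic acid
Conditions: Me2C(OMe)2, TsOH·H2O (cat.), rt
Reagents that add atoms: 2,2-dimethoxypropane, COC(C)(C)OC
Why: Acid-catalysed transketalisation should close the five-membered dioxolanone on the α-hydroxy acid unit only, leaving the CH2CO2H arm free and the quaternary centre untouched.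

Step 2
Reactants: 2 dioxolanone acid
Product: 4 (S)-3-hydroxy-3-methyldihydrofuran-2(3H)-one, via hydroxyethyl dioxolanone 3 (not isolated)
Conditions: BH3·SMe2, THF, 0 °C to rt; MeOH; then TsOH·H2O (cat.), CH2Cl2, rt
Reagents that add atoms: none
Why: Borane reduction is chemoselective for the free carboxylic acid, and acid-catalysed translactonisation (5-exo-trig attack of the new primary alcohol on the acylal carbonyl) should then expel acetone.

Step 3
Reactants: 4 hydroxy lactone
Product: 5 (S)-3-methyl-3-(triethylsilyloxy)dihydrofuran-2(3H)-one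
Conditions: Et3SiOTf, 2,6-lutidine, CH2Cl2, −78 to 0 °C
Reagents that add atoms: triethylsilyl trifluoromethanesulfonate, CC[Si](CC)(CC)OS(=O)(=O)C(F)(F)F
Why: Silyl triflate silylation is the routine way to cap a hindered tertiary α-hydroxy lactone.

Step 4
Reactants: 5 silyloxy lactone
Product: 6 (S)-5-hydroxy-3-methyl-3-(triethylsilyloxy)pentan-2-one
Conditions: MeLi (1.05 equiv), THF, −78 °C; AcOH, −78 °C
Reagents that add atoms: methyllithium, [Li]C
Why: Mono-addition of an organolithium to a lactone stops at the lithium lactolate at low temperature and should give the methyl ketone (in equilibrium with its cyclic hemiketal) after a cold acidic quench that also suppresses silyl migration.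

Step 5
Reactants: 6 hydroxy ketone
Product: 7 (S)-3-methyl-4-oxo-3-(triethylsilyloxy)pentanal
Conditions: TEMPO (cat.), PhI(OAc)2, CH2Cl2, rt
Reagents that add atoms: none
Why: Oxoammonium oxidation converts the primary alcohol of the open-chain tautomer into the aldehyde under non-basic conditions, which avoids β-elimination of the silyloxy group.

Step 6
Reactants: 8 (R)-3-bromo-2-hydroxy-2-methylpropanoic acid
Product: 10 (S)-2,3-dihydroxy-2-methylpropanoic acid, via sodium 2-methylglycidate 9 (not isolated)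
Conditions: NaOH (aq.), 80 °C; then HCl to pH 2
Reagents that add atoms: sodium hydroxide, [Na+].[OH-]
Why: Intramolecular Williamson closure to the glycidate and SN2 opening by hydroxide at the CH2 carbon never touch the quaternary centre, so its geometry is kept (the descriptor changes from R to S only because Br is replaced by O).

Step 7
Reactants: 10 diol acid
Product: 11 methyl (S)-2,2,4-trimethyl-1,3-dioxolane-4-carboxylate
Conditions: Me2C(OMe)2, MeOH, TsOH·H2O (cat.), rt
Reagents that add atoms: 2,2-dimethoxypropane, COC(C)(C)OC; methanol, CO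
Why: Under acid catalysis the 1,2-diol should form the acetonide while the acid undergoes Fischer esterification, methanol diverting any dioxolanone to the methyl ester.

Step 8
Reactants: 11 acetonide ester
Product: 12 (S)-2,2,4-trimethyl-1,3-dioxolane-4-carbaldehyde
Conditions: iBu2AlH, CH2Cl2, −78 °C; aq. potassium sodium tartrate
Reagents that add atoms: none
Why: Partial reduction of an α-alkoxy ester with iBu2AlH stops at the chelated aluminium hemiacetal at −78 °C, and the aldehyde cannot epimerise because its α-carbon is quaternary.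

Step 9
Reactants: 13 itaconic acid 4-methyl ester
Product: 15 methyl 3-(hydroxymethyl)but-3-enoate, via mixed carbonic anhydride 14 (not isolated)
Conditions: EtOCOCl, N-methylmorpholine, THF, −15 °C; then NaBH4, THF/H2O, 0 °C
Reagents that add atoms: none
Why: Activation of the free acrylic acid as a mixed carbonic anhydride followed by borohydride 1,2-reduction should give the allylic alcohol while the methyl ester is left alone.

Step 10
Reactants: 15 hydroxy ester
Product: 16 methyl 3-[(tert-butyldiphenylsilyloxy)methyl]but-3-enoate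
Conditions: tBuPh2SiCl, imidazole, CH2Cl2, rt
Reagents that add atoms: tert-butyl(chloro)diphenylsilane, CC(C)(C)[Si](Cl)(c1ccccc1)c1ccccc1
Why: Standard silylation of a primary allylic alcohol, done without delay so that the hydroxy ester cannot lactonise.

Step 11
Reactants: 16 silyloxy ester
Product: 17 3-[(tert-butyldiphenylsilyloxy)methyl]but-3-enoic acid
Conditions: Me3SnOH, 1,2-dichloroethane, 70 °C; then 1 M HCl wash
Reagents that add atoms: trimethyltin hydroxide, C[Sn](C)(C)O
Why: Tin hydroxide ester cleavage is close to neutral, so the 1,1-disubstituted double bond should not move into conjugation as it could under aqueous alkali.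

Step 12
Reactants: 17 butenoic acid; 18 (R)-4-benzyloxazolidin-2-one
Product: 21 (R)-4-benzyl-3-{3-[(tert-butyldiphenylsilyloxy)methyl]but-3-enoyl}oxazolidin-2-one, via mixed pivalic anhydride 19 (not isolated), via lithium oxazolidinide 20 (not isolated)
Conditions: 17, tBuCOCl, Et3N, THF, −78 to 0 °C; then 20 (from 18, n-BuLi, THF, −78 °C), −78 to 0 °C
Reagents that add atoms: none
Why: N-Acylation of the lithiated Evans auxiliary by a mixed pivalic anhydride is fast at low temperature, which keeps the β,γ-double bond in place.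

Step 13
Reactants: 21 N-acyl oxazolidinone; 7 keto aldehyde
Product: 23 (R)-4-benzyl-3-[(2R,3S,5S)-2-{3-[(tert-butyldiphenylsilyl)oxy]prop-1-en-2-yl}-3-hydroxy-5-methyl-6-oxo-5-[(triethylsilyl)oxy]heptanoyl]oxazolidin-2-one, via boron Z-enolate 22 (not isolated)
Conditions: Bu2BOTf, iPr2NEt, CH2Cl2, −78 to 0 °C; 7, −78 to 0 °C; then H2O2, MeOH, aq. NaH2PO4/Na2HPO4 (pH 7), 0 °C
Reagents that add atoms: none
Why: Evans syn-aldol reaction in which the Z-boron enolate reacts at its α-carbon through a Zimmerman–Traxler chair on the face away from the benzyl group, so that the (R)-auxiliary sets C7 (R) and C8 (S) with the 2-propenyl branch and the hydroxyl syn, the aldehyde of 7 reacting in preference to its hindered ketone.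

Step 14
Reactants: 23 aldol adduct
Product: 24 S-ethyl (2R,3S,5S)-2-{3-[(tert-butyldiphenylsilyl)oxy]prop-1-en-2-yl}-3-hydroxy-5-methyl-6-oxo-5-[(triethylsilyl)oxy]heptanethioate
Conditions: EtSH, n-BuLi, THF, 0 °C; AcOH
Reagents that add atoms: ethanethiol, CCS
Why: Thiolate transacylation at the exocyclic imide carbonyl releases the auxiliary, and the weakly basic lithium thiolate should cause neither retro-aldol cleavage nor double-bond migration.

Step 15
Reactants: 25 (R)-3-bromo-2-methylpropan-1-ol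
Product: 26 (R)-(3-bromo-2-methylpropoxy)triethylsilane
Conditions: Et3SiCl, imidazole, CH2Cl2, 0 °C
Reagents that add atoms: chlorotriethylsilane, CC[Si](Cl)(CC)CC
Why: Routine silylation of a primary alcohol, the triethylsilyl group being chosen so that it can later leave together with the tertiary one on C10.

Step 16
Reactants: 24 thioester; 26 bromide
Product: 28 (3S,5S,6R,9S)-6-{3-[(tert-butyldiphenylsilyl)oxy]prop-1-en-2-yl}-5-hydroxy-3,9-dimethyl-3,10-bis[(triethylsilyl)oxy]decane-2,7-dione, via alkylzinc bromide 27 (not isolated)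
Conditions: 26, Zn dust, I2 (5 mol %), DMA, 80 °C; then 24, PdCl2(PPh3)2 (10 mol %), toluene, rt
Reagents that add atoms: none
Why: Fukuyama coupling in which zerovalent palladium inserts into the C–S bond, transmetalates with the alkylzinc bromide (3 equiv, one being spent on the free hydroxyl) and reductively eliminates the C5–C6 ketone under neutral conditions that spare the methyl ketone, the silyl ethers and the C4 and C7 centres.

Step 17
Reactants: 28 β-hydroxy ketone; 12 acetonide aldehyde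
Product: 29 (3S,5S,6S,7S,9S)-6-{3-[(tert-butyldiphenylsilyl)oxy]prop-1-en-2-yl}-7-hydroxy-3,9-dimethyl-2-oxo-3,10-bis[(triethylsilyl)oxy]decan-5-yl (S)-2,2,4-trimethyl-1,3-dioxolane-4-carboxylate
Conditions: SmI2 (30 mol %) premixed with 12 (4 equiv), THF, −10 °C
Reagents that add atoms: none
Why: Evans–Tishchenko reduction in which the C8 hydroxyl forms a hemiacetal with 12 and trivalent samarium holds it and the C6 ketone in a six-membered chair, so that hydride passes to C6 to give a hydroxyl anti to the C8–O bond (C6 becomes S) while O8 is acylated by the side chain in the same event, the distant C1 ketone being out of reach.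

Step 18
Reactants: 29 hydroxy ester
Product: 30 (3S,5S,6R,7S,9S)-7-[(tert-butyldimethylsilyl)oxy]-6-{3-[(tert-butyldiphenylsilyl)oxy]prop-1-en-2-yl}-3,9-dimethyl-2-oxo-3,10-bis[(triethylsilyl)oxy]decan-5-yl (S)-2,2,4-trimethyl-1,3-dioxolane-4-carboxylate
Conditions: tBuMe2SiOTf, 2,6-lutidine, CH2Cl2, −78 °C
Reagents that add atoms: tert-butyldimethylsilyl trifluoromethanesulfonate, CC(C)(C)[Si](C)(C)OS(=O)(=O)C(F)(F)F
Why: Silyl triflate silylation of the secondary C6 hydroxyl at −78 °C should outrun enol silylation of the methyl ketone, and the silyl ether blocks both γ-lactonisation onto C3 and acyl migration from O8.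

Step 19
Reactants: 30 tetrasilyl ether
Product: 31 (3S,5S,6R,7S,9S)-7-[(tert-butyldimethylsilyl)oxy]-6-{3-[(tert-butyldiphenylsilyl)oxy]prop-1-en-2-yl}-3,10-dihydroxy-3,9-dimethyl-2-oxodecan-5-yl (S)-2,2,4-trimethyl-1,3-dioxolane-4-carboxylate
Conditions: HF·pyridine, pyridine, THF, 0 °C to rt
Reagents that add atoms: none
Why: Selective desilylation, since buffered HF·pyridine cleaves the two triethylsilyl ethers (primary at C3, tertiary at C10) much faster than the hindered secondary tert-butyldimethylsilyl and the tert-butyldiphenylsilyl ether and does not touch the acetonide.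

Step 20
Reactants: 31 diol
Product: 33 (2S,4S,5R,6S,8S)-4-[(tert-butyldimethylsilyl)oxy]-5-{3-[(tert-butyldiphenylsilyl)oxy]prop-1-en-2-yl}-8-hydroxy-2,8-dimethyl-9-oxo-6-{[(S)-2,2,4-trimethyl-1,3-dioxolane-4-carbonyl]oxy}decanoic acid, via C3 aldehyde 32 (not isolated)
Conditions: TEMPO (cat.), PhI(OAc)2, CH2Cl2, rt; then NaClO2, NaH2PO4, 2-methyl-2-butene, tBuOH/H2O, rt
Reagents that add atoms: sodium chlorite, [Na+].[O-]Cl=O
Why: Oxoammonium oxidation of the primary alcohol followed in the same flask by Pinnick oxidation should give the acid without epimerising C4, the tertiary α-ketol hydroxyl being inert to both oxidants.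

Step 21
Reactants: 33 seco acid
Product: 35 (3S,5S,6R,7S,9S)-9-acetyl-5-[(tert-butyldimethylsilyl)oxy]-6-{3-[(tert-butyldiphenylsilyl)oxy]prop-1-en-2-yl}-3,9-dimethyl-2-oxooxonan-7-yl (S)-2,2,4-trimethyl-1,3-dioxolane-4-carboxylate, via mixed aryl anhydride 34 (not isolated)
Conditions: 2-methyl-6-nitrobenzoic anhydride, DMAP, toluene, 60 °C, slow addition of 33 (1 mM final)
Reagents that add atoms: none
Why: Shiina macrolactonisation in which the mixed anhydride is turned into an acylpyridinium that the C10 hydroxyl, the only free hydroxyl, traps under high dilution, the branches at C4, C6, C7, C8 and C10 favouring the folded chain needed for nine-membered ring closure.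

Step 22
Reactants: 35 nine-membered lactone
Product: 37 (4S,6S,7R,8S,10S)-6-[(tert-butyldimethylsilyl)oxy]-12-[(tert-butyldiphenylsilyl)oxy]-3,10-epoxy-1-oxogermacra-2,11(13)-dien-8-yl (S)-2,2,4-trimethyl-1,3-dioxolane-4-carboxylate, via hemiketal 36 (not isolated)
Conditions: LiN(SiMe3)2 (2.2 equiv), THF, −78 to −40 °C; AcOH; then CSA (cat.), MgSO4, CH2Cl2, rt
Reagents that add atoms: none
Why: LiN(SiMe3)2 removes a proton from the acetyl methyl group (C2), and the lithium enolate, held four atoms from the lactone carbonyl C3, should add to it to form C2–C3 and a bicyclic lithium hemiketalate, which after protonation (36) loses water under acid catalysis to give the vinylogous ester O–C3=C2–C1=O. The closest known reaction type is the base-mediated intramolecular Claisen condensation and cyclodehydration of acyclic α-acyloxy ketones to 3(2H)-furanones; here the ester is a nine-membered lactone, so the same bond also turns the ring made of O and C3–C10 into the ten-membered carbocycle C1–C10. The furanone ring closes by 5-exo-trig attack of the enolate carbon on the ester carbonyl, and the carbocycle closes through that same bond as a transannular, formally 10-exo-trig, event. No stereocentre is created, and C4, C6, C7, C8 and C10 are carried through because no bond to them is broken. The selectivity needed is deprotonation at C2 (unhindered methyl ketone, pKa near 20) and not at C4 (tertiary ester α-hydrogen, pKa near 25, whose loss would epimerise the methyl centre), which a bulky amide base at −78 °C should secure, while the C8 ester has no α-hydrogen and could be reached by the enolate only through a seven-membered transition state. Should the adduct open to the α'-hydroxy-1,3-diketone, the same acid treatment converges on 37.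

Step 23
Reactants: 37 furanone
Product: 38 (4S,6S,7S,8S,10S)-3,10-epoxy-6,12-dihydroxy-1-oxogermacra-2,11(13)-dien-8-yl (S)-2,2,4-trimethyl-1,3-dioxolane-4-carboxylate
Conditions: HF·pyridine, THF, 0 °C to rt
Reagents that add atoms: none
Why: Fluoride cleavage of both remaining silyl ethers under acidic, non-basic conditions should avoid O8-to-O6 acyl migration and leave ester, acetonide and furanone intact.

Step 24
Reactants: 38 diol
Product: 41 (4S,6S,7S,8S,10S)-3,10-epoxy-1-oxogermacra-2,11(13)-dien-12,6-olid-8-yl (S)-2,2,4-trimethyl-1,3-dioxolane-4-carboxylate, via hydroxy enal 39 (not isolated), via lactol 40 (not isolated)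
Conditions: TEMPO (cat.), PhI(OAc)2, CH2Cl2, rt
Reagents that add atoms: none
Why: Oxidative lactonisation of a 2-methylene-1,4-diol, in which oxoammonium oxidation of the primary allylic alcohol gives the enal, the C6 hydroxyl traps it as a five-membered lactol and a second oxidation gives the α-methylene-γ-butyrolactone, cis-fused because C6 and C7 are already set.

Step 25
Reactants: 41 lactone acetonide
Product: 42 (4S,6S,7S,8S,10S)-3,10-epoxy-1-oxogermacra-2,11(13)-dien-12,6-olid-8-yl (S)-2,3-dihydroxy-2-methylpropanoate (CNP0263764.3)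
Conditions: CF3CO2H/H2O (4:1), 0 °C
Reagents that add atoms: none
Why: Acid hydrolysis of the terminal acetonide, which ester, lactone and vinylogous ester should survive, with no base present that could add to the methylene lactone or cause translactonisation.

**Compound list**

1 | (S)-citramalic acid | OC(=O)[C@](C)(CC(=O)O)O | starting material
2 | 2-[(4S)-2,2,4-trimethyl-5-oxo-1,3-dioxolan-4-yl]acetic acid | O=C1OC(C)(C)O[C@@]1(C)CC(=O)O | intermediate
3 | (S)-5-(2-hydroxyethyl)-2,2,5-trimethyl-1,3-dioxolan-4-one (formed in situ) | O=C1OC(C)(C)O[C@@]1(C)CCO | intermediate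
4 | (S)-3-hydroxy-3-methyldihydrofuran-2(3H)-one | O=C1OCC[C@]1(C)O | intermediate
5 | (S)-3-methyl-3-(triethylsilyloxy)dihydrofuran-2(3H)-one | O=C1OCC[C@]1(C)O[Si](CC)(CC)CC | intermediate
6 | (S)-5-hydroxy-3-methyl-3-(triethylsilyloxy)pentan-2-one | CC(=O)[C@](C)(CCO)O[Si](CC)(CC)CC | intermediate
7 | (S)-3-methyl-4-oxo-3-(triethylsilyloxy)pentanal (C8, C9, C10, C14, C1, C2) | CC(=O)[C@](C)(CC=O)O[Si](CC)(CC)CC | intermediate
8 | (R)-3-bromo-2-hydroxy-2-methylpropanoic acid | OC(=O)[C@@](C)(O)CBr | starting material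
9 | sodium (S)-2-methyloxirane-2-carboxylate (formed in situ) | [Na+].[O-]C(=O)[C@]1(C)CO1 | intermediate
10 | (S)-2,3-dihydroxy-2-methylpropanoic acid | OC(=O)[C@@](C)(O)CO | intermediate
11 | methyl (S)-2,2,4-trimethyl-1,3-dioxolane-4-carboxylate | COC(=O)[C@@]1(C)OC(C)(C)OC1 | intermediate
12 | (S)-2,2,4-trimethyl-1,3-dioxolane-4-carbaldehyde | O=C[C@@]1(C)OC(C)(C)OC1 | intermediate
13 | itaconic acid 4-methyl ester (4-methoxy-2-methylidene-4-oxobutanoic acid) | COC(=O)CC(=C)C(=O)O | starting material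
14 | ethyl carbonic mixed anhydride of 13 (formed in situ) | COC(=O)CC(=C)C(=O)OC(=O)OCC | intermediate
15 | methyl 3-(hydroxymethyl)but-3-enoate | COC(=O)CC(=C)CO | intermediate
16 | methyl 3-[(tert-butyldiphenylsilyloxy)methyl]but-3-enoate | COC(=O)CC(=C)CO[Si](c1ccccc1)(c1ccccc1)C(C)(C)C | intermediate
17 | 3-[(tert-butyldiphenylsilyloxy)methyl]but-3-enoic acid (C6, C7, C11, C13, C12) | OC(=O)CC(=C)CO[Si](c1ccccc1)(c1ccccc1)C(C)(C)C | intermediate
18 | (R)-4-benzyloxazolidin-2-one | O=C1N[C@H](Cc2ccccc2)CO1 | starting material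
19 | pivalic mixed anhydride of 17 (formed in situ) | CC(C)(C)C(=O)OC(=O)CC(=C)CO[Si](c1ccccc1)(c1ccccc1)C(C)(C)C | intermediate
20 | lithium salt of 18 (formed in situ) | [Li+].O=C1[N-][C@H](Cc2ccccc2)CO1 | intermediate
21 | (R)-4-benzyl-3-{3-[(tert-butyldiphenylsilyloxy)methyl]but-3-enoyl}oxazolidin-2-one | O=C1OC[C@@H](Cc2ccccc2)N1C(=O)CC(=C)CO[Si](c3ccccc3)(c3ccccc3)C(C)(C)C | intermediate
22 | dibutylboron Z-enolate of 21 (formed in situ) | O=C1OC[C@@H](Cc2ccccc2)N1/C(OB(CCCC)CCCC)=C/C(=C)CO[Si](c3ccccc3)(c3ccccc3)C(C)(C)C | intermediate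
23 | (R)-4-benzyl-3-[(2R,3S,5S)-2-{3-[(tert-butyldiphenylsilyl)oxy]prop-1-en-2-yl}-3-hydroxy-5-methyl-6-oxo-5-[(triethylsilyl)oxy]heptanoyl]oxazolidin-2-one | O=C1OC[C@@H](Cc2ccccc2)N1C(=O)[C@H](C(=C)CO[Si](c3ccccc3)(c3ccccc3)C(C)(C)C)[C@@H](O)C[C@](C)(O[Si](CC)(CC)CC)C(C)=O | intermediate
24 | S-ethyl (2R,3S,5S)-2-{3-[(tert-butyldiphenylsilyl)oxy]prop-1-en-2-yl}-3-hydroxy-5-methyl-6-oxo-5-[(triethylsilyl)oxy]heptanethioate | CCSC(=O)[C@H](C(=C)CO[Si](c1ccccc1)(c1ccccc1)C(C)(C)C)[C@@H](O)C[C@](C)(O[Si](CC)(CC)CC)C(C)=O | intermediate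
25 | (R)-3-bromo-2-methylpropan-1-ol | BrC[C@H](C)CO | starting material
26 | (R)-(3-bromo-2-methylpropoxy)triethylsilane | BrC[C@H](C)CO[Si](CC)(CC)CC | intermediate
27 | (R)-[2-methyl-3-(triethylsilyloxy)propyl]zinc bromide (formed in situ) | Br[Zn]C[C@H](C)CO[Si](CC)(CC)CC | intermediate
28 | (3S,5S,6R,9S)-6-{3-[(tert-butyldiphenylsilyl)oxy]prop-1-en-2-yl}-5-hydroxy-3,9-dimethyl-3,10-bis[(triethylsilyl)oxy]decane-2,7-dione | CC[Si](CC)(CC)OC[C@@H](C)CC(=O)[C@H](C(=C)CO[Si](c1ccccc1)(c1ccccc1)C(C)(C)C)[C@@H](O)C[C@](C)(O[Si](CC)(CC)CC)C(C)=O | intermediate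
29 | (3S,5S,6S,7S,9S)-6-{3-[(tert-butyldiphenylsilyl)oxy]prop-1-en-2-yl}-7-hydroxy-3,9-dimethyl-2-oxo-3,10-bis[(triethylsilyl)oxy]decan-5-yl (S)-2,2,4-trimethyl-1,3-dioxolane-4-carboxylate | CC[Si](CC)(CC)OC[C@@H](C)C[C@H](O)[C@H](C(=C)CO[Si](c1ccccc1)(c1ccccc1)C(C)(C)C)[C@@H](OC(=O)[C@@]2(C)OC(C)(C)OC2)C[C@](C)(O[Si](CC)(CC)CC)C(C)=O | intermediate
30 | (3S,5S,6R,7S,9S)-7-[(tert-butyldimethylsilyl)oxy]-6-{3-[(tert-butyldiphenylsilyl)oxy]prop-1-en-2-yl}-3,9-dimethyl-2-oxo-3,10-bis[(triethylsilyl)oxy]decan-5-yl (S)-2,2,4-trimethyl-1,3-dioxolane-4-carboxylate | CC[Si](CC)(CC)OC[C@@H](C)C[C@H](O[Si](C)(C)C(C)(C)C)[C@H](C(=C)CO[Si](c1ccccc1)(c1ccccc1)C(C)(C)C)[C@@H](OC(=O)[C@@]2(C)OC(C)(C)OC2)C[C@](C)(O[Si](CC)(CC)CC)C(C)=O | intermediate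
31 | (3S,5S,6R,7S,9S)-7-[(tert-butyldimethylsilyl)oxy]-6-{3-[(tert-butyldiphenylsilyl)oxy]prop-1-en-2-yl}-3,10-dihydroxy-3,9-dimethyl-2-oxodecan-5-yl (S)-2,2,4-trimethyl-1,3-dioxolane-4-carboxylate | OC[C@@H](C)C[C@H](O[Si](C)(C)C(C)(C)C)[C@H](C(=C)CO[Si](c1ccccc1)(c1ccccc1)C(C)(C)C)[C@@H](OC(=O)[C@@]2(C)OC(C)(C)OC2)C[C@](C)(O)C(C)=O | intermediate
32 | C3 aldehyde of 31, (2S,4S,5R,6S,8S)-4-[(tert-butyldimethylsilyl)oxy]-5-{3-[(tert-butyldiphenylsilyl)oxy]prop-1-en-2-yl}-8-hydroxy-2,8-dimethyl-1,9-dioxodecan-6-yl (S)-2,2,4-trimethyl-1,3-dioxolane-4-carboxylate (formed in situ) | O=C[C@@H](C)C[C@H](O[Si](C)(C)C(C)(C)C)[C@H](C(=C)CO[Si](c1ccccc1)(c1ccccc1)C(C)(C)C)[C@@H](OC(=O)[C@@]2(C)OC(C)(C)OC2)C[C@](C)(O)C(C)=O | intermediate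
33 | seco acid, (2S,4S,5R,6S,8S)-4-[(tert-butyldimethylsilyl)oxy]-5-{3-[(tert-butyldiphenylsilyl)oxy]prop-1-en-2-yl}-8-hydroxy-2,8-dimethyl-9-oxo-6-{[(S)-2,2,4-trimethyl-1,3-dioxolane-4-carbonyl]oxy}decanoic acid | OC(=O)[C@@H](C)C[C@H](O[Si](C)(C)C(C)(C)C)[C@H](C(=C)CO[Si](c1ccccc1)(c1ccccc1)C(C)(C)C)[C@@H](OC(=O)[C@@]2(C)OC(C)(C)OC2)C[C@](C)(O)C(C)=O | intermediate
34 | mixed anhydride of 33 with 2-methyl-6-nitrobenzoic acid (formed in situ) | Cc1cccc([N+](=O)[O-])c1C(=O)OC(=O)[C@@H](C)C[C@H](O[Si](C)(C)C(C)(C)C)[C@H](C(=C)CO[Si](c2ccccc2)(c2ccccc2)C(C)(C)C)[C@@H](OC(=O)[C@@]3(C)OC(C)(C)OC3)C[C@](C)(O)C(C)=O | intermediate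
35 | nine-membered lactone, (3S,5S,6R,7S,9S)-9-acetyl-5-[(tert-butyldimethylsilyl)oxy]-6-{3-[(tert-butyldiphenylsilyl)oxy]prop-1-en-2-yl}-3,9-dimethyl-2-oxooxonan-7-yl (S)-2,2,4-trimethyl-1,3-dioxolane-4-carboxylate | C=C(CO[Si](c1ccccc1)(c1ccccc1)C(C)(C)C)[C@H]1[C@@H](O[Si](C)(C)C(C)(C)C)C[C@H](C)C(=O)O[C@](C)(C(C)=O)C[C@@H]1OC(=O)[C@@]2(C)OC(C)(C)OC2 | intermediate
36 | bicyclic hemiketal, the 3-hydroxy-2,3-dihydro form of 37 (C3 epimers; formed in situ) | C=C(CO[Si](c1ccccc1)(c1ccccc1)C(C)(C)C)[C@H]1[C@@H](O[Si](C)(C)C(C)(C)C)C[C@H](C)C2(O)CC(=O)[C@](C)(C[C@@H]1OC(=O)[C@@]3(C)OC(C)(C)OC3)O2 | intermediate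
37 | furanone-bridged carbocycle, (4S,6S,7R,8S,10S)-6-[(tert-butyldimethylsilyl)oxy]-12-[(tert-butyldiphenylsilyl)oxy]-3,10-epoxy-1-oxogermacra-2,11(13)-dien-8-yl (S)-2,2,4-trimethyl-1,3-dioxolane-4-carboxylate | C=C(CO[Si](c1ccccc1)(c1ccccc1)C(C)(C)C)[C@H]1[C@@H](O[Si](C)(C)C(C)(C)C)C[C@H](C)C2=CC(=O)[C@](C)(C[C@@H]1OC(=O)[C@@]3(C)OC(C)(C)OC3)O2 | intermediate
38 | (4S,6S,7S,8S,10S)-3,10-epoxy-6,12-dihydroxy-1-oxogermacra-2,11(13)-dien-8-yl (S)-2,2,4-trimethyl-1,3-dioxolane-4-carboxylate | C=C(CO)[C@H]1[C@@H](O)C[C@H](C)C2=CC(=O)[C@](C)(C[C@@H]1OC(=O)[C@@]3(C)OC(C)(C)OC3)O2 | intermediate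
39 | 12-aldehyde (enal) of 38 (formed in situ) | C=C(C=O)[C@H]1[C@@H](O)C[C@H](C)C2=CC(=O)[C@](C)(C[C@@H]1OC(=O)[C@@]3(C)OC(C)(C)OC3)O2 | intermediate
40 | 12,6-lactol of 39 (C12 epimers; formed in situ) | C=C1C(O)O[C@H]2C[C@H](C)C3=CC(=O)[C@](C)(C[C@H](OC(=O)[C@@]4(C)OC(C)(C)OC4)[C@@H]12)O3 | intermediate
41 | (4S,6S,7S,8S,10S)-3,10-epoxy-1-oxogermacra-2,11(13)-dien-12,6-olid-8-yl (S)-2,2,4-trimethyl-1,3-dioxolane-4-carboxylate | C=C1C(=O)O[C@H]2C[C@H](C)C3=CC(=O)[C@](C)(C[C@H](OC(=O)[C@@]4(C)OC(C)(C)OC4)[C@@H]12)O3 | intermediate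
42 | CNP0263764.3, (4S,6S,7S,8S,10S)-3,10-epoxy-1-oxogermacra-2,11(13)-dien-12,6-olid-8-yl (S)-2,3-dihydroxy-2-methylpropanoate | C=C1C(=O)O[C@H]2C[C@H](C)C3=CC(=O)[C@](C)(C[C@H](OC(=O)[C@@](C)(O)CO)[C@@H]12)O3 | target

**Step count**

Total: 25 steps. Longest linear sequence: 17 steps (from 1 to 42; steps 1–5, 13, 14 and 16–25).

**Steps most likely to fail**

1. Step 22. What may go wrong: deprotonation at C4 with epimerisation or ketene-type opening of the lactone, reversal of the addition, or intermolecular condensation because the folded conformer that brings C2 to C3 is thinly populated. The fallback sets out from 30 and comes back at 37; it closes the carbocycle first and makes the furanone afterwards. The acetyl group of 30 would be brominated through its lithium enolate (LiN(SiMe3)2, then N-bromosuccinimide) to the bromomethyl ketone F1. The primary triethylsilyl ether would be cleaved selectively (PPTS, MeOH, 0 °C) to the primary alcohol F2, which would be oxidised (TEMPO, PhI(OAc)2) to the aldehyde F3. An intramolecular Reformatsky reaction with SmI2 at high dilution should give the ten-membered β-hydroxy ketone F4, and Dess–Martin oxidation the 1,3-diketone F5. HF·pyridine would free the tertiary alcohol to give the hydroxy diketone F6, whose acid-catalysed cyclodehydration (CSA) gives 37.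

2. Step 21. What may go wrong: oligomerisation (diolide formation) outrunning attack of the hindered, electron-poor tertiary α-ketol hydroxyl on the activated acid. The fallback sets out from 30 and comes back at 35; it closes the ring onto a smaller tertiary propargylic carbinol and restores the acetyl group afterwards. Compound 30 would be converted into the enol triflate F7 (LiN(SiMe3)2, PhNTf2), which would be eliminated to the terminal alkyne F8 (LiN(iPr)2, THF, −78 °C). Both triethylsilyl ethers would be cleaved (HF·pyridine, pyridine) to the alkyne diol F9, which would be oxidised as in step 20 through the alkyne aldehyde F10 to the alkyne acid F11. Shiina lactonisation through the mixed anhydride F12 should give the nine-membered propargylic lactone F13. Markovnikov hydration catalysed by Ph3PAuNTf2 in wet dioxane, guided by the neighbouring ester carbonyl, returns the acetyl group and thus 35.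

3. Step 17. What may go wrong: hydride transfer from the hindered hemiacetal of 12 being slow, so that self-Tishchenko dimerisation of the aldehyde, hemiketal formation with the C1 ketone or 1,3-acyl migration take over. The fallback sets out from 28 and comes back at 30; it separates the reduction from the introduction of the side chain. The Evans–Tishchenko reduction would be run with acetaldehyde as the hydride donor to give the C8 acetate F14, which would be silylated at O6 (tBuMe2SiOTf, 2,6-lutidine) to the silyl ether F15. Methanolysis of the acetate (K2CO3, MeOH) would give the C8 alcohol F16. The side-chain acid F17, from 11 with LiOH, would be activated as its mixed anhydride F18 (2,4,6-trichlorobenzoyl chloride, Et3N) and coupled with F16 under DMAP catalysis (Yamaguchi esterification) to return 30.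

Further compounds
F1 | step 22 | bromomethyl ketone of 30 (Br on C2) | CC[Si](CC)(CC)OC[C@@H](C)C[C@H](O[Si](C)(C)C(C)(C)C)[C@H](C(=C)CO[Si](c1ccccc1)(c1ccccc1)C(C)(C)C)[C@@H](OC(=O)[C@@]2(C)OC(C)(C)OC2)C[C@](C)(O[Si](CC)(CC)CC)C(=O)CBr
F2 | step 22 | primary alcohol (C3–OH) of F1 | OC[C@@H](C)C[C@H](O[Si](C)(C)C(C)(C)C)[C@H](C(=C)CO[Si](c1ccccc1)(c1ccccc1)C(C)(C)C)[C@@H](OC(=O)[C@@]2(C)OC(C)(C)OC2)C[C@](C)(O[Si](CC)(CC)CC)C(=O)CBr
F3 | step 22 | C3 aldehyde of F2 | O=C[C@@H](C)C[C@H](O[Si](C)(C)C(C)(C)C)[C@H](C(=C)CO[Si](c1ccccc1)(c1ccccc1)C(C)(C)C)[C@@H](OC(=O)[C@@]2(C)OC(C)(C)OC2)C[C@](C)(O[Si](CC)(CC)CC)C(=O)CBr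
F4 | step 22 | ten-membered 3-hydroxy-1-ketone with C10–OSiEt3 (C3 epimers) | C=C(CO[Si](c1ccccc1)(c1ccccc1)C(C)(C)C)[C@H]1[C@@H](O[Si](C)(C)C(C)(C)C)C[C@H](C)C(O)CC(=O)[C@@](C)(O[Si](CC)(CC)CC)C[C@@H]1OC(=O)[C@@]2(C)OC(C)(C)OC2
F5 | step 22 | ten-membered 1,3-diketone with C10–OSiEt3 | C=C(CO[Si](c1ccccc1)(c1ccccc1)C(C)(C)C)[C@H]1[C@@H](O[Si](C)(C)C(C)(C)C)C[C@H](C)C(=O)CC(=O)[C@@](C)(O[Si](CC)(CC)CC)C[C@@H]1OC(=O)[C@@]2(C)OC(C)(C)OC2
F6 | step 22 | ten-membered 10-hydroxy-1,3-diketone | C=C(CO[Si](c1ccccc1)(c1ccccc1)C(C)(C)C)[C@H]1[C@@H](O[Si](C)(C)C(C)(C)C)C[C@H](C)C(=O)CC(=O)[C@@](C)(O)C[C@@H]1OC(=O)[C@@]2(C)OC(C)(C)OC2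
F7 | step 21 | enol triflate of 30 (C1(OTf)=C2H2) | CC[Si](CC)(CC)OC[C@@H](C)C[C@H](O[Si](C)(C)C(C)(C)C)[C@H](C(=C)CO[Si](c1ccccc1)(c1ccccc1)C(C)(C)C)[C@@H](OC(=O)[C@@]2(C)OC(C)(C)OC2)C[C@](C)(O[Si](CC)(CC)CC)C(=C)OS(=O)(=O)C(F)(F)F
F8 | step 21 | terminal alkyne (C1≡C2) | CC[Si](CC)(CC)OC[C@@H](C)C[C@H](O[Si](C)(C)C(C)(C)C)[C@H](C(=C)CO[Si](c1ccccc1)(c1ccccc1)C(C)(C)C)[C@@H](OC(=O)[C@@]2(C)OC(C)(C)OC2)C[C@](C)(O[Si](CC)(CC)CC)C#C
F9 | step 21 | alkyne diol (C3–OH, C10–OH) | OC[C@@H](C)C[C@H](O[Si](C)(C)C(C)(C)C)[C@H](C(=C)CO[Si](c1ccccc1)(c1ccccc1)C(C)(C)C)[C@@H](OC(=O)[C@@]2(C)OC(C)(C)OC2)C[C@](C)(O)C#C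
F10 | step 21 | alkyne aldehyde (C3 aldehyde of F9) | O=C[C@@H](C)C[C@H](O[Si](C)(C)C(C)(C)C)[C@H](C(=C)CO[Si](c1ccccc1)(c1ccccc1)C(C)(C)C)[C@@H](OC(=O)[C@@]2(C)OC(C)(C)OC2)C[C@](C)(O)C#C
F11 | step 21 | alkyne seco acid | OC(=O)[C@@H](C)C[C@H](O[Si](C)(C)C(C)(C)C)[C@H](C(=C)CO[Si](c1ccccc1)(c1ccccc1)C(C)(C)C)[C@@H](OC(=O)[C@@]2(C)OC(C)(C)OC2)C[C@](C)(O)C#C
F12 | step 21 | mixed anhydride of F11 with 2-methyl-6-nitrobenzoic acid | Cc1cccc([N+](=O)[O-])c1C(=O)OC(=O)[C@@H](C)C[C@H](O[Si](C)(C)C(C)(C)C)[C@H](C(=C)CO[Si](c2ccccc2)(c2ccccc2)C(C)(C)C)[C@@H](OC(=O)[C@@]3(C)OC(C)(C)OC3)C[C@](C)(O)C#C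
F13 | step 21 | nine-membered propargylic lactone (ethynyl in place of acetyl on C10) | C=C(CO[Si](c1ccccc1)(c1ccccc1)C(C)(C)C)[C@H]1[C@@H](O[Si](C)(C)C(C)(C)C)C[C@H](C)C(=O)O[C@](C)(C#C)C[C@@H]1OC(=O)[C@@]2(C)OC(C)(C)OC2
F14 | step 17 | C8 acetate with free C6 hydroxyl | CC[Si](CC)(CC)OC[C@@H](C)C[C@H](O)[C@H](C(=C)CO[Si](c1ccccc1)(c1ccccc1)C(C)(C)C)[C@@H](OC(C)=O)C[C@](C)(O[Si](CC)(CC)CC)C(C)=O
F15 | step 17 | C8 acetate with C6 tert-butyldimethylsilyl ether | CC[Si](CC)(CC)OC[C@@H](C)C[C@H](O[Si](C)(C)C(C)(C)C)[C@H](C(=C)CO[Si](c1ccccc1)(c1ccccc1)C(C)(C)C)[C@@H](OC(C)=O)C[C@](C)(O[Si](CC)(CC)CC)C(C)=O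
F16 | step 17 | C8 alcohol with C6 tert-butyldimethylsilyl ether | CC[Si](CC)(CC)OC[C@@H](C)C[C@H](O[Si](C)(C)C(C)(C)C)[C@H](C(=C)CO[Si](c1ccccc1)(c1ccccc1)C(C)(C)C)[C@@H](O)C[C@](C)(O[Si](CC)(CC)CC)C(C)=O
F17 | step 17 | (S)-2,2,4-trimethyl-1,3-dioxolane-4-carboxylic acid | OC(=O)[C@@]1(C)OC(C)(C)OC1
F18 | step 17 | mixed anhydride of F17 with 2,4,6-trichlorobenzoic acid | O=C(OC(=O)c1c(Cl)cc(Cl)cc1Cl)[C@@]2(C)OC(C)(C)OC2
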